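The eta run, at 70 °C with 0.65 mM of G and [X] at 0.050 M, still shows 76.8% of its X after 5.00 h, which reads as a first-order constant of 0.0528 h⁻¹.

| flask | X | G | temperature | remark | time |
|---|---|---|---|---|---|
| eta | 0.050 M | 0.65 mM | 70 °C | run made earlier |  |
| theta | 0.050 M | 0.98 mM | 92 °C | run made earlier |  |
| zeta | 0.10 M | 1.3 mM | 70 °C | run made earlier |  |
| north | 0.050 M | 1.3 mM | 60 °C |  | 8.0 h |
| north-east | 0.050 M | 1.3 mM | 80 °C |  | 8.0 h |
| east | 0.050 M | 1.3 mM | 100 °C |  | 8.0 h |

eta run (percent of the X charged)

| time / h | D / % | L / % | Q / % | X / % |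
|---|---|---|---|---|
| 0.417 | 1.0 | 1.0 | 0.2 | 97.1 |
| 0.667 | 3.7 | 0.6 | 1.4 | 96.6 |
| 1.33 | 6.2 | 1.7 | 1.1 | 94.1 |
| 2.00 | 10.2 | 1.3 | 0.7 | 89.5 |
| 3.00 | 13.3 | 1.0 | 1.6 | 85.9 |
| 5.00 | 24.5 | 0.2 | 0.5 | 76.8 |

theta run (percent of the X charged)

| time / min | D / % | L / % | Q / % | X / % |
|---|---|---|---|---|
| 15.0 | 8.6 | 1.8 | 2.0 | 89.6 |
| 30.0 | 16.6 | 0 | 2.4 | 81.6 |
| 50.0 | 27.3 | 1.4 | 0.3 | 71.0 |
| 60.0 | 30.2 | 0 | 0 | 66.9 |
| 80.0 | 39.1 | 1.4 | 1.8 | 58.9 |
| 90.0 | 42.0 | 0 | 2.4 | 56.9 |

zeta run (percent of the X charged)

| time / h | D / % | L / % | Q / % | X / % |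
|---|---|---|---|---|
| 0.417 | 1.7 | 0.6 | 0 | 95.6 |
| 1.33 | 8.5 | 0.4 | 1.0 | 90.9 |
| 2.50 | 14.7 | 0 | 0.2 | 83.6 |
| 4.00 | 21.7 | 0 | 0.2 | 76.9 |
| 5.00 | 26.3 | 0 | 1.4 | 72.0 |

(each reading ± 1 percentage point)

* which of these there is most of at the end, counted by the X in it, north (Q / L / X / D)
* which of these there is most of at the end, counted by the X in it, north-east (Q / L / X / D)
* which of these there is most of at the end, counted by the X in it, east (Q / L / X / D)
* amount of the one of these that there is most of at the end, in percent of the X charged, north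
* amount of the one of these that there is most of at the end, in percent of the X charged, north-east
* amount of the one of these that there is most of at the end, in percent of the X charged, east

- the analysis behind the earlier runs scatters by 1 percentage point, standard deviation

The theta run, at the same [X], reads 0.376 h⁻¹ from its last point. I turn the settings one at a time.

G first: by hand the constant scales with [G], but no two runs differ in [G] alone. The zeta run, with twice the [X] and twice the [G], reads 0.0657 h⁻¹, which is 1.24 times eta's. So the scaling stays my assumption, and I hold to [X] of 0.050 M, where the three new flasks stand.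

Temperature next: per unit of G, theta reads 4.72 times eta over 22.0 K, so the constant doubles every 9.82 K. East, at 100 °C, lies above theta's 92 °C, so it is an extrapolation.

For north that gives 13.3 h. This is τ, my estimate of the time in which X falls to half at [X] 0.050 M, [G] 1.3 mM and 60 °C.

Time last: it enters as n = t/τ, the number of half-times, and I take X left as one half to the power n. The catalyst forms can hold 2.60% of the X charged, so by my reckoning D passes X near n of one.

| | | |
|---|---|---|
| north | n 0.602 | X 65.9% |
| north-east | n 2.47 | X 18.0% |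
| east | n 10.1 | X 0.0898% |

The forecast gives X at 65% for north, D at 84% for north-east, and D at 97% for east, “with about 2% held on catalyst”. My north-east leaves D near 79.4% if the catalyst forms hold their full share, which is lower than the forecast's figure.

    X + G → L (k = 2.10 L mol⁻¹ min⁻¹, Ea = 59.0 kJ mol⁻¹)
    L → Q (k = 0.130 min⁻¹, Ea = 90.0 kJ mol⁻¹)
    Q ⇌ G + D (K = 0.0540 M, k = 0.0500 min⁻¹, Ea = 101 kJ mol⁻¹, ΔH = −25.0 kJ mol⁻¹)
    (constants at 60 °C)

North ends with X at 68.4% against D at 29.8%, north-east with D at 82.2%, and east with D at 96.8%; X is most in north, where n of 0.602 stands below one. In north, with the other concentrations held at their charge and each step taken forward, X + G → L has the longest half-life of the steps, 4.2 h, and while X fell from 82.9% at 4.00 h to 68.4% at 8.00 h, Q was the resting state, at 53.0% and then 52.5% of the catalyst charged. Carried to north read at 15 h, τ of 13.3 h gives n of 1.13 and X of 45.8%; that reading holds X at 46.9% and D, now the most, at 51.4%.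

The readings stem from a simulated flask with constants of no real substance; the scatter is artificial.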